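**Retrosynthetic overview**
1. Monotesone A ⇒ bis-silyl ether 11. Fluoride-labile iPr3Si groups sit on O-7 and O-3'; the acid- and hydrogenolysis-sensitive 4'-O-prenyl ether is carried from the start.
2. (2S)-11 ⇒ racemic flavanone 10. The single stereocentre is secured by kinetic resolution: asymmetric transfer hydrogenation removes the 2R antipode.
3. 10 ⇒ chalcone 9. Ring C is the only ring made, by 6-endo oxa-Michael closure of a phenol oxygen onto C2; rings A and B are bought.
4. 9 ⇒ ketone 3 + aldehyde 7. The key C2–C3 bond comes from an intermolecular Claisen–Schmidt aldol condensation.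
5. 3 ⇐ phloroacetophenone 1 (4-O-silylation); 7 ⇐ 3,4-dihydroxybenzaldehyde 4 (regioselective 4-O-prenylation, then 3-O-silylation).

Assumption: iPr3SiCl and prenyl bromide count as commercial starting materials and are numbered; racemic compounds are drawn without a stereo label at C2.

**Route**

Step 1
Reactants: 1 2',4',6'-trihydroxyacetophenone (dried); 2 triisopropylsilyl chloride
Product: 3 1-[2,6-dihydroxy-4-(triisopropylsilyloxy)phenyl]ethanone
Conditions: iPr3SiCl (1.05 equiv), imidazole (2.2 equiv), DMF, 0 °C to rt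
Reagents that add atoms: triisopropylsilyl chloride (2), CC(C)[Si](Cl)(C(C)C)C(C)C
Why: Imidazole-mediated O-silylation goes selectively to the 4-OH because it is the only phenol that is neither hydrogen-bonded to the acetyl group nor flanked by it, and a fluoride-labile group is chosen because the later prenyl ether tolerates neither acid nor hydrogenolysis.

Step 2
Reactants: 4 3,4-dihydroxybenzaldehyde; 5 prenyl bromide (1-bromo-3-methylbut-2-ene)
Product: 6 3-hydroxy-4-[(3-methylbut-2-en-1-yl)oxy]benzaldehyde
Conditions: prenyl bromide (1.1 equiv), NaHCO3 (1.5 equiv), DMF, 40 °C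
Reagents that add atoms: prenyl bromide (5), CC(C)=CCBr
Why: Williamson etherification under weak-base control, in which NaHCO3 ionises only the more acidic 4-OH (para to the formyl group), so the allylic bromide alkylates O-4 and leaves O-3 free.

Step 3
Reactants: 6 3-hydroxy-4-[(3-methylbut-2-en-1-yl)oxy]benzaldehyde; 2 triisopropylsilyl chloride
Product: 7 4-[(3-methylbut-2-en-1-yl)oxy]-3-(triisopropylsilyloxy)benzaldehyde
Conditions: iPr3SiCl (1.2 equiv), imidazole (2.5 equiv), DMF, rt
Reagents that add atoms: triisopropylsilyl chloride (2), CC(C)[Si](Cl)(C(C)C)C(C)C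
Why: Imidazole-mediated O-silylation masks the remaining phenol so that it neither consumes base nor deactivates the aldehyde as a phenoxide in the aldol step.

Step 4
Reactants: 3 1-[2,6-dihydroxy-4-(triisopropylsilyloxy)phenyl]ethanone; 7 4-[(3-methylbut-2-en-1-yl)oxy]-3-(triisopropylsilyloxy)benzaldehyde
Product: 9 (E)-1-[2,6-dihydroxy-4-(triisopropylsilyloxy)phenyl]-3-{4-[(3-methylbut-2-en-1-yl)oxy]-3-(triisopropylsilyloxy)phenyl}prop-2-en-1-one, via aldol adduct 8 (not isolated)
Conditions: LiN(SiMe3)2 (4.5 equiv), THF, −78 °C to rt, 16 h; then AcOH, 0 °C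
Reagents that add atoms: none
Why: Claisen–Schmidt (crossed aldol) condensation, in which the lithium enolate of the bis-phenoxide of 3 adds to the non-enolisable aldehyde 7 and the aldolate 8 eliminates by E1cB on warming with excess amide base to the conjugated E-enone, under hydroxide-free conditions that the aryl silyl ethers and the prenyl ether survive.

Step 5
Reactants: 9 (E)-chalcone from step 4
Product: 10 rac-5-hydroxy-2-{4-[(3-methylbut-2-en-1-yl)oxy]-3-(triisopropylsilyloxy)phenyl}-7-(triisopropylsilyloxy)chroman-4-one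
Conditions: NaOAc (3 equiv), EtOH, 60 °C
Reagents that add atoms: none
Why: Base-catalysed 6-endo-trig intramolecular oxa-Michael addition (chalcone–flavanone isomerisation) lies far on the flavanone side for 2',6'-dihydroxychalcones because one phenol closes ring C while the other keeps its hydrogen bond to the carbonyl, and C2 is formed here as a racemate.

Step 6
Reactants: 10 racemic flavanone from step 5
Product: 11 (2S)-5-hydroxy-2-{4-[(3-methylbut-2-en-1-yl)oxy]-3-(triisopropylsilyloxy)phenyl}-7-(triisopropylsilyloxy)chroman-4-one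
Conditions: (C5Me5)RhCl[(R,R)-TsNCHPhCHPhNH2] (1 mol%), HCO2H/Et3N (5:2), EtOAc, 25 °C, stopped at 52–55% conversion (chiral HPLC); chromatography
Reagents that add atoms: none
Why: Kinetic resolution by Noyori–Ikariya asymmetric transfer hydrogenation, in which the (R,R)-catalyst delivers hydride to the carbonyl face that gives the (4R)-carbinol, a face that is the easy cis-forming one only in the (2R)-ketone, so that antipode is reduced to the polar cis-(2R,4R)-flavan-4-ol while the (2S)-ketone is recovered in at least 99% ee once conversion passes 50%, which fixes the only stereocentre of the target.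

Step 7
Reactants: 11 (2S)-bis-silyl flavanone from step 6
Product: 12 Monotesone A, (2S)-5,7-dihydroxy-2-{3-hydroxy-4-[(3-methylbut-2-en-1-yl)oxy]phenyl}chroman-4-one
Conditions: Bu4NF (2.4 equiv), AcOH (2.4 equiv), THF, 0 °C to rt
Reagents that add atoms: none
Why: Fluoride-mediated desilylation of both aryl silyl ethers under acetic-acid buffering leaves the aryl prenyl ether untouched and, with no strong base and no free 4'-OH to open ring C, does not racemise C2.

**Compound list**
1 | 2',4',6'-trihydroxyacetophenone | CC(=O)c1c(O)cc(O)cc1O | starting material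
2 | triisopropylsilyl chloride | CC(C)[Si](Cl)(C(C)C)C(C)C | starting material
3 | 1-[2,6-dihydroxy-4-(triisopropylsilyloxy)phenyl]ethanone | CC(=O)c1c(O)cc(O[Si](C(C)C)(C(C)C)C(C)C)cc1O | intermediate
4 | 3,4-dihydroxybenzaldehyde | O=Cc1ccc(O)c(O)c1 | starting material
5 | prenyl bromide (1-bromo-3-methylbut-2-ene) | CC(C)=CCBr | starting material
6 | 3-hydroxy-4-[(3-methylbut-2-en-1-yl)oxy]benzaldehyde | CC(C)=CCOc1ccc(C=O)cc1O | intermediate
7 | 4-[(3-methylbut-2-en-1-yl)oxy]-3-(triisopropylsilyloxy)benzaldehyde | CC(C)=CCOc1ccc(C=O)cc1O[Si](C(C)C)(C(C)C)C(C)C | intermediate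
8 | rac-1-[2,6-dihydroxy-4-(triisopropylsilyloxy)phenyl]-3-hydroxy-3-{4-[(3-methylbut-2-en-1-yl)oxy]-3-(triisopropylsilyloxy)phenyl}propan-1-one (aldol adduct, present as its lithium aldolate) | CC(C)=CCOc1ccc(C(O)CC(=O)c2c(O)cc(O[Si](C(C)C)(C(C)C)C(C)C)cc2O)cc1O[Si](C(C)C)(C(C)C)C(C)C | intermediate
9 | (E)-1-[2,6-dihydroxy-4-(triisopropylsilyloxy)phenyl]-3-{4-[(3-methylbut-2-en-1-yl)oxy]-3-(triisopropylsilyloxy)phenyl}prop-2-en-1-one | CC(C)=CCOc1ccc(/C=C/C(=O)c2c(O)cc(O[Si](C(C)C)(C(C)C)C(C)C)cc2O)cc1O[Si](C(C)C)(C(C)C)C(C)C | intermediate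
10 | rac-5-hydroxy-2-{4-[(3-methylbut-2-en-1-yl)oxy]-3-(triisopropylsilyloxy)phenyl}-7-(triisopropylsilyloxy)chroman-4-one | CC(C)=CCOc1ccc(C2CC(=O)c3c(O)cc(O[Si](C(C)C)(C(C)C)C(C)C)cc3O2)cc1O[Si](C(C)C)(C(C)C)C(C)C | intermediate
11 | (2S)-5-hydroxy-2-{4-[(3-methylbut-2-en-1-yl)oxy]-3-(triisopropylsilyloxy)phenyl}-7-(triisopropylsilyloxy)chroman-4-one | CC(C)=CCOc1ccc([C@@H]2CC(=O)c3c(O)cc(O[Si](C(C)C)(C(C)C)C(C)C)cc3O2)cc1O[Si](C(C)C)(C(C)C)C(C)C | intermediate
12 | Monotesone A, (2S)-5,7-dihydroxy-2-{3-hydroxy-4-[(3-methylbut-2-en-1-yl)oxy]phenyl}chroman-4-one | CC(C)=CCOc1ccc([C@@H]2CC(=O)c3c(O)cc(O)cc3O2)cc1O | target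

**Totals**
Total step count: 7. Longest linear sequence: 6 steps (4 → 6 → 7 → 9 → 10 → 11 → 12).

**Steps most likely to fail, with fallbacks**

Step 4 (polyanion Claisen–Schmidt condensation). The trianion of 3 may react sluggishly or stop at the aldol stage. The fallback sets out again from 3 and 7 and separates addition from ring closure. The aldol addition alone is run with LiN(SiMe3)2 (3.3 equiv) in THF at −78 °C and quenched cold with AcOH, and the β-hydroxy ketone 8 is isolated. Ring C is then closed by an intramolecular Mitsunobu etherification (PPh3, diisopropyl azodicarboxylate, THF, 0 °C), in which the activated benzylic alcohol is displaced by an ortho phenol; any enone formed by elimination closes to the same product on brief NaOAc treatment. This comes back to the route at racemic flavanone 10 and bypasses chalcone 9 and step 5. No compound outside the list is made (F0).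

Step 6 (kinetic resolution). The ketone is electron-rich and hydrogen-bonded to the 5-OH, so the transfer hydrogenation may be slow or poorly selective. The fallback sets out from racemic 10 and separates the enantiomers physically by preparative supercritical-fluid chromatography on an amylose tris(3,5-dimethylphenylcarbamate) phase (CO2/iPrOH), coming back to the route at 11. The unwanted antipode, (2R)-5-hydroxy-2-{4-[(3-methylbut-2-en-1-yl)oxy]-3-(triisopropylsilyloxy)phenyl}-7-(triisopropylsilyloxy)chroman-4-one F1, is re-equilibrated to racemic 10 with catalytic 1,8-diazabicyclo[5.4.0]undec-7-ene in THF (ring opening to chalcone 9 and reclosure) and recycled.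

Step 1 (regioselective mono-silylation). Over-silylation or mixtures are possible. The fallback sets out from unprotected 1 and aldehyde 7. They are condensed directly as the polyanion (LiN(SiMe3)2, 5.5 equiv, THF, −78 °C to rt, AcOH quench) to (E)-3-{4-[(3-methylbut-2-en-1-yl)oxy]-3-(triisopropylsilyloxy)phenyl}-1-(2,4,6-trihydroxyphenyl)prop-2-en-1-one F2. This is cyclised (NaOAc, EtOH, 60 °C) to rac-5,7-dihydroxy-2-{4-[(3-methylbut-2-en-1-yl)oxy]-3-(triisopropylsilyloxy)phenyl}chroman-4-one F3. Only the acidic, non-chelated 7-OH of F3 is then silylated (iPr3SiCl 1.05 equiv, imidazole, DMF, 0 °C; the 5-OH stays locked in its hydrogen bond to the carbonyl), which comes back to the route at 10.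

**Further compounds**
F0 | step 4 | none | none
F1 | step 6 | (2R)-5-hydroxy-2-{4-[(3-methylbut-2-en-1-yl)oxy]-3-(triisopropylsilyloxy)phenyl}-7-(triisopropylsilyloxy)chroman-4-one | CC(C)=CCOc1ccc([C@H]2CC(=O)c3c(O)cc(O[Si](C(C)C)(C(C)C)C(C)C)cc3O2)cc1O[Si](C(C)C)(C(C)C)C(C)C
F2 | step 1 | (E)-3-{4-[(3-methylbut-2-en-1-yl)oxy]-3-(triisopropylsilyloxy)phenyl}-1-(2,4,6-trihydroxyphenyl)prop-2-en-1-one | CC(C)=CCOc1ccc(/C=C/C(=O)c2c(O)cc(O)cc2O)cc1O[Si](C(C)C)(C(C)C)C(C)C
F3 | step 1 | rac-5,7-dihydroxy-2-{4-[(3-methylbut-2-en-1-yl)oxy]-3-(triisopropylsilyloxy)phenyl}chroman-4-one | CC(C)=CCOc1ccc(C2CC(=O)c3c(O)cc(O)cc3O2)cc1O[Si](C(C)C)(C(C)C)C(C)C
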